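With time, target in this flask leaks into its isomer, so reckon how far the leak gets by the reading.

    solid substrate ⇌ dissolved substrate, rate k1*(cs1 - [dissolved substrate]) while solid is left; crystals form when [dissolved substrate] > cs1 (cs1 = 0.074 M, k1 = 0.631 s⁻¹)
    dissolved substrate + reagent → target (k2 = 111 L mol⁻¹ s⁻¹)
    solid product ⇌ target, rate k3*(cs3 - [target]) while solid is left; crystals form when [target] > cs3 (cs3 = 33 mM, k3 = 0.442 s⁻¹)
    2 reagent → homo dimer (k4 = 16.6 L mol⁻¹ s⁻¹)
    target ⇌ isomer of the product (K5 = 0.53, k5 = 0.00443 s⁻¹)
    gas ⇌ reagent, rate k6*(csat - [reagent]) (k6 = 10.1 s⁻¹, csat = 4.8 mM)

solid substrate 0.10 M; gas 4.8 mM (held); time 1.0 min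

1. amount of target and solid product together at 1.0 min, in percent of the solid substrate charged
2. concentration of dissolved substrate in solution at 1.0 min, in percent of saturation

- for target the solid product is counted in
- for a step with 2 of a species take k times the square, and two of it per event
- as a solid, counted per litre of solution: solid substrate, solid product
- at the start none of reagent is dissolved
- at the start none of the solid substrate is in solution
- dissolved substrate means what is dissolved; the solid is not counted in it
- run time (flask): 1.0 min

Start with the front of the run. Dissolving has a clock of 1.58 s, and dissolved substrate decays pseudo-first-order with a clock of 1.88 s if c(reagent) stands at saturation. Both are far shorter than the run, and transfer from the gas is quicker still. Allow the decay half of the run: c(dissolved substrate) ends below <0.001% of saturation.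

The charge exceeds what solution and isomer can hold, so solid product stands and holds c(target) at its solubility. The isomer then gains at a steady rate and falls back with the constant 0.502 min⁻¹. Divide that gain by this constant and time drops out. What remains is the equilibrium constant times the solubility of target, per charge: 17.5%. Call it the isomer ceiling, the thermodynamic limit of the leak. The isomer climbs towards it first-order with the back constant. Take the charge as fully converted, and I reckon y at 93.1%.

The forecast says 92.8% and <0.001%: “Practically all the charge therefore becomes target”. Its yield lies just below mine.

The flask gives 92.9% and 0%, so the forecast stands. Moved alone, solid substrate shifts y by 5 points at 0.0564 M and at 0.452 M; the time does so at 0.127 min and, with y falling, at 2.33 min. Put the ceiling to use at that last time: it reckons the isomer at 12.1% of the charge, which leaves y at 87.9%.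

Now take the flask left until 4.0 min. The ceiling gives y as 84.8%. The computed result there is 84.8%.

(The rate constants are invented; the rest is arithmetic.)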